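**Retrosynthetic overview**

- Rings: A is the hydroquinone ring (O1 is its ether oxygen), B the catechol-type ring, C the para-phenylene, and D the meta-phenylene (C1 carries the CH2CH2 bridge, C3 the ether oxygen). All four rings are bought. The 18-membered macrocycle is the only ring made, and it is closed in the penultimate step.
- Key disconnection: O1 (ring A)–C3 (ring D). The free ring A phenol adds to a ring D aryne (C3≡C4) that fluoride releases from an ortho-silylaryl triflate.
- Enabling feature: ring D carries only the bridge at C1, and its ether carbon C3 sits next to an unsubstituted C4–H. The pair C3–O/C4–H is therefore the retron of an aryne O–H addition. The free C5–H can host a temporary chlorine beside the triple bond that steers O1 to C3.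
- Seco chain: two hydroboration/B-alkyl Suzuki couplings build the CH2CH2 bridges (A–B first, then C–D) without any alkene reduction. A Chan–Lam coupling between them makes the ring B–O–ring C ether.
- End game: one hydrogenolysis removes the steering chlorine and both benzyl ethers.

Key step: step 10

Remark: the target has no stereocentre and no stable atropisomerism is assumed, so no stereocontrol is needed. The four aromatic starting materials are taken as catalogue chemicals.

**Step 1**
Reactants: 1 4-(benzyloxy)phenol
Product: 2 4-(benzyloxy)-2-bromophenol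
Conditions: NBS (1.0 equiv), MeCN, 0 °C
Reagents that add atoms: N-bromosuccinimide, O=C1CCC(=O)N1Br
Why: Electrophilic aromatic bromination goes ortho to the free OH, the stronger donor, because the position para to it is blocked by the benzyloxy group.

**Step 2**
Reactants: 2 4-(benzyloxy)-2-bromophenol
Product: 3 4-(benzyloxy)-2-bromo-1-(methoxymethoxy)benzene
Conditions: NaH, THF/DMF, 0 °C; MOMCl, 0 °C → rt
Reagents that add atoms: chloromethyl methyl ether, COCCl
Why: Williamson-type O-alkylation of the sodium phenoxide masks O1 of ring A as a MOM acetal, which survives base, boranes and organolithium and is orthogonal to the benzyl ethers.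

**Step 3**
Reactants: 4 4-(benzyloxy)-3-hydroxybenzaldehyde
Product: 5 2-(benzyloxy)-5-vinylphenol
Conditions: MePPh3Br (2.5 equiv), KOt-Bu (2.5 equiv), THF, 0 °C → rt
Reagents that add atoms: methyltriphenylphosphonium bromide, C[P+](c1ccccc1)(c1ccccc1)c1ccccc1.[Br-]
Why: Wittig methylenation works on the free phenol because excess ylide first deprotonates it, and the resulting meta phenoxide is not conjugated with the aldehyde and does not deactivate it.

**Step 4**
Reactants: 5 2-(benzyloxy)-5-vinylphenol; 3 4-(benzyloxy)-2-bromo-1-(methoxymethoxy)benzene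
Product: 7 2-(benzyloxy)-5-{2-[5-(benzyloxy)-2-(methoxymethoxy)phenyl]ethyl}phenol, via bis-boryl adduct 6 (not isolated)
Conditions: 9-BBN (2.2 equiv), THF, 0 °C → rt; then 3, PdCl2(dppf) (5 mol %), 3 M aq NaOH, THF, 65 °C
Reagents that add atoms: none
Why: Anti-Markovnikov hydroboration of the styrene (one further equivalent of borane is consumed by the OH and hydrolysed later) followed by B-alkyl Suzuki–Miyaura coupling with the aryl bromide gives the A–B CH2CH2 bridge directly at the right oxidation level.

**Step 5**
Reactants: 7 2-(benzyloxy)-5-{2-[5-(benzyloxy)-2-(methoxymethoxy)phenyl]ethyl}phenol; 8 (4-vinylphenyl)boronic acid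
Product: 9 4-(benzyloxy)-2-{2-[4-(benzyloxy)-3-(4-vinylphenoxy)phenyl]ethyl}-1-(methoxymethoxy)benzene
Conditions: Cu(OAc)2 (2 equiv), pyridine (5 equiv), 4 Å MS, CH2Cl2, dry air, rt
Reagents that add atoms: none
Why: Chan–Lam coupling (boron-to-copper transmetalation, then C–O reductive elimination from trivalent copper) arylates the only free phenol at room temperature, which spares the vinyl group, the MOM acetal and the benzyl ethers.

**Step 6**
Reactants: 10 2-bromo-6-chlorophenol
Product: 11 2-bromo-6-chloro-4-iodophenol
Conditions: NIS (1.05 equiv), TsOH·H2O (10 mol %), MeCN, rt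
Reagents that add atoms: N-iodosuccinimide, O=C1CCC(=O)N1I
Why: Electrophilic aromatic iodination can only go para to the OH because both ortho positions carry halogens.

**Step 7**
Reactants: 9 4-(benzyloxy)-2-{2-[4-(benzyloxy)-3-(4-vinylphenoxy)phenyl]ethyl}-1-(methoxymethoxy)benzene; 11 2-bromo-6-chloro-4-iodophenol
Product: 13 4-{2-[4-(2-(benzyloxy)-5-{2-[5-(benzyloxy)-2-(methoxymethoxy)phenyl]ethyl}phenoxy)phenyl]ethyl}-2-bromo-6-chlorophenol, via alkylborane 12 (not isolated)
Conditions: 9-BBN (1.2 equiv), THF, rt; then 11, PdCl2(dppf) (5 mol %), 3 M aq NaOH (4 equiv), THF, rt → 40 °C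
Reagents that add atoms: none
Why: In this hydroboration/B-alkyl Suzuki–Miyaura coupling, zerovalent palladium inserts into the unhindered C–I bond much faster than into the C–Br bond (flanked by the phenoxide oxygen) or the C–Cl bond, so the C–D bridge forms with both steering halogens intact.

**Step 8**
Reactants: 13 4-{2-[4-(2-(benzyloxy)-5-{2-[5-(benzyloxy)-2-(methoxymethoxy)phenyl]ethyl}phenoxy)phenyl]ethyl}-2-bromo-6-chlorophenol
Product: 16 4-{2-[4-(2-(benzyloxy)-5-{2-[5-(benzyloxy)-2-(methoxymethoxy)phenyl]ethyl}phenoxy)phenyl]ethyl}-2-chloro-6-(trimethylsilyl)phenyl trifluoromethanesulfonate, via trimethylsilyl ether 14 (not isolated), via lithium phenoxide 15 (not isolated)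
Conditions: HMDS, THF, 70 °C, then evaporation; n-BuLi (1.1 equiv), THF, −100 → −78 °C; Tf2O (1.3 equiv), −78 °C → −20 °C
Reagents that add atoms: hexamethyldisilazane, C[Si](C)(C)N[Si](C)(C)C; trifluoromethanesulfonic anhydride, O=S(=O)(OS(=O)(=O)C(F)(F)F)C(F)(F)F
Why: O-silylation of the only free OH, bromine–lithium exchange (far faster than any deprotonation at this temperature) and retro-Brook O→C silyl shift place SiMe3 on ring D C3, and Tf2O traps the released phenoxide, which is the standard one-flask route from ortho-bromophenols to ortho-silylaryl triflates; the C5–Cl bond is meta to the carbanion and cannot eliminate.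

**Step 9**
Reactants: 16 MOM-protected silylaryl triflate (name as in step 8)
Product: 17 4-{2-[4-(2-(benzyloxy)-5-{2-[5-(benzyloxy)-2-hydroxyphenyl]ethyl}phenoxy)phenyl]ethyl}-2-chloro-6-(trimethylsilyl)phenyl trifluoromethanesulfonate
Conditions: conc. HCl (cat.), MeOH/THF 1:1, 45 °C
Reagents that add atoms: none
Why: Acid-catalysed acetal exchange cleaves the MOM group and frees O1–H, while the benzyl ethers and triflate are acid-stable and the C–Si bond sits on an electron-poor ring (OTf, Cl) that resists protodesilylation.

**Step 10**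
Reactants: 17 seco phenol with the ring D ortho-silylaryl triflate (name as in step 9)
Product: 19 ring D C5-chloro di-O-benzyl dihydroptychantol A (the target macrocycle with both phenols as benzyl ethers and Cl on ring D meta to both O1 and the bridge), via chloroaryne 18 (not isolated)
Conditions: CsF (4 equiv), MeCN/THF 4:1, 17 added by syringe pump over 16 h, final 0.5 mM, 25 → 40 °C
Reagents that add atoms: none
Why: Proposed new method: fluoride attacks the SiMe3 group on ring D C3, the C4 triflate leaves and the 3-chloro-5-alkylbenzyne 18 (C3≡C4) forms, while the same basic medium holds the ring A O1–H as a caesium phenoxide or fluoride-bound phenol. O1 adds to C3 and the aryl anion that appears on C4 takes up the proton brought in by the phenol, so the triple bond receives O and H on neighbouring carbons and the 18-membered ring closes by a formally 18-exo-dig intramolecular nucleophilic addition; no stereocentre is formed. The closest known reaction type is the intermolecular O-arylation of phenols by ortho-silylaryl triflates with CsF in MeCN at room temperature, and tethered O-nucleophiles are known to capture arynes in small-ring closures only, so the macrocyclic mode is what is new. Site selectivity (C3 against C4) rests on the C5 chlorine beside the triple bond: its inductive pull distorts the aryne so that the far carbon C3 is the more linear and electrophilic one, it stabilises the charge growing on the adjacent C4, and it shields C4 sterically, whereas the C1 alkyl group lies too far away to matter, so the isomeric para-bridged 19-membered ring should be suppressed. Chemoselectivity rests on O1–H being the only free OH (both other phenols are benzyl ethers), and fast protonation of the C4 anion in this protic setting should outrun loss of chloride. Ring closure against oligomerisation rests on slow addition at sub-millimolar concentration, on the aryne being formed in the rate-limiting step so that it never accumulates, and on the two flexible CH2CH2 bridges that leave the ring nearly strain-free.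

**Step 11**
Reactants: 19 ring D C5-chloro di-O-benzyl dihydroptychantol A
Product: 20 dihydroptychantol A
Conditions: H2 (1 atm), 10% Pd/C, NaOAc (1.5 equiv), EtOAc/MeOH 1:1, rt
Reagents that add atoms: none
Why: Heterogeneous palladium-catalysed hydrogenolysis cleaves both benzylic C–O bonds and the aryl C–Cl bond in one operation, while the diaryl ethers and the saturated bridges are inert.

**Compound list**

1 | 4-(benzyloxy)phenol | Oc1ccc(OCc2ccccc2)cc1 | starting material
2 | 4-(benzyloxy)-2-bromophenol | Oc1ccc(OCc2ccccc2)cc1Br | intermediate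
3 | 4-(benzyloxy)-2-bromo-1-(methoxymethoxy)benzene | COCOc1ccc(OCc2ccccc2)cc1Br | intermediate
4 | 4-(benzyloxy)-3-hydroxybenzaldehyde | O=Cc1ccc(OCc2ccccc2)c(O)c1 | starting material
5 | 2-(benzyloxy)-5-vinylphenol | C=Cc1ccc(OCc2ccccc2)c(O)c1 | intermediate
6 | bis-boryl adduct of 5 (9-BBN on the terminal carbon and on the phenol oxygen) | C(Cc1ccc(OCc2ccccc2)c(OB2C3CCCC2CCC3)c1)B1C2CCCC1CCC2 | intermediate
7 | 2-(benzyloxy)-5-{2-[5-(benzyloxy)-2-(methoxymethoxy)phenyl]ethyl}phenol | COCOc1ccc(OCc2ccccc2)cc1CCc1ccc(OCc2ccccc2)c(O)c1 | intermediate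
8 | (4-vinylphenyl)boronic acid | C=Cc1ccc(B(O)O)cc1 | starting material
9 | 4-(benzyloxy)-2-{2-[4-(benzyloxy)-3-(4-vinylphenoxy)phenyl]ethyl}-1-(methoxymethoxy)benzene | COCOc1ccc(OCc2ccccc2)cc1CCc1ccc(OCc2ccccc2)c(Oc2ccc(C=C)cc2)c1 | intermediate
10 | 2-bromo-6-chlorophenol | Oc1c(Cl)cccc1Br | starting material
11 | 2-bromo-6-chloro-4-iodophenol | Oc1c(Cl)cc(I)cc1Br | intermediate
12 | B-(2-arylethyl)-9-BBN from 9 | COCOc1ccc(OCc2ccccc2)cc1CCc1ccc(OCc2ccccc2)c(Oc2ccc(CCB3C4CCCC3CCC4)cc2)c1 | intermediate
13 | seco bromochlorophenol (name in step 7) | COCOc1ccc(OCc2ccccc2)cc1CCc1ccc(OCc2ccccc2)c(Oc2ccc(CCc3cc(Cl)c(O)c(Br)c3)cc2)c1 | intermediate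
14 | O-trimethylsilyl ether of 13 | COCOc1ccc(OCc2ccccc2)cc1CCc1ccc(OCc2ccccc2)c(Oc2ccc(CCc3cc(Cl)c(O[Si](C)(C)C)c(Br)c3)cc2)c1 | intermediate
15 | lithium 2-chloro-6-(trimethylsilyl)phenoxide of the seco chain | [Li+].COCOc1ccc(OCc2ccccc2)cc1CCc1ccc(OCc2ccccc2)c(Oc2ccc(CCc3cc(Cl)c([O-])c([Si](C)(C)C)c3)cc2)c1 | intermediate
16 | MOM-protected silylaryl triflate (name in step 8) | COCOc1ccc(OCc2ccccc2)cc1CCc1ccc(OCc2ccccc2)c(Oc2ccc(CCc3cc(Cl)c(OS(=O)(=O)C(F)(F)F)c([Si](C)(C)C)c3)cc2)c1 | intermediate
17 | seco phenol silylaryl triflate (name in step 9) | Oc1ccc(OCc2ccccc2)cc1CCc1ccc(OCc2ccccc2)c(Oc2ccc(CCc3cc(Cl)c(OS(=O)(=O)C(F)(F)F)c([Si](C)(C)C)c3)cc2)c1 | intermediate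
18 | seco phenol with ring D as the 3-chloro-5-alkylbenzyne (C3≡C4) | Oc1ccc(OCc2ccccc2)cc1CCc1ccc(OCc2ccccc2)c(Oc2ccc(CCC3=CC#CC(Cl)=C3)cc2)c1 | intermediate
19 | ring D C5-chloro di-O-benzyl dihydroptychantol A | c1ccccc1COc1ccc2c(c1)CCc1ccc(OCc3ccccc3)c(c1)Oc1ccc(cc1)CCc1cc(Cl)cc(c1)O2 | intermediate
20 | dihydroptychantol A | Oc1ccc2c(c1)CCc1ccc(O)c(c1)Oc1ccc(cc1)CCc1cccc(c1)O2 | target

**Step count**

- Total step count: 11.
- Longest linear sequence: 9 (steps 1, 2, 4, 5, 7, 8, 9, 10, 11).

**Steps most likely to fail**

1. **Step 10.**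
   - Risks: the aryne may be captured by the phenol of a second molecule (oligomerisation), by fluoride or by the solvent before the chain ends meet. The triflyl group may be transferred to the phenoxide before elimination. The C4 anion may lose chloride.
   - Fallback (known chemistry): an intramolecular Ullmann ether synthesis on a plain aryl bromide, setting out from 9 and rejoining the route at 20.
   - Hydroboration of 9 (giving 12) and B-alkyl Suzuki coupling with 1-bromo-3-iodobenzene (PdCl2(dppf), aq NaOH, THF, rt) should give the MOM-protected 3-bromophenyl seco compound F1.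
   - HCl in MeOH/THF should free the ring A phenol and give the seco bromophenol F2.
   - CuI, N,N-dimethylglycine and Cs2CO3 in dioxane at 110 °C and 2 mM should close the same O1–C3 bond and give di-O-benzyl dihydroptychantol A F3.
   - Hydrogenolysis over Pd/C then leads to 20.

2. **Step 8.**
   - Risks: n-BuLi may lithiate next to the MOM acetal or at a benzylic ether CH2. The aryllithium may be protonated before the silyl shift. Triflation of the hindered phenoxide may stay incomplete.
   - Fallback: the silyl triflate is built on the small ring D block and joined to the chain without base or organolithium. It sets out from 10 and 9 and rejoins the route at 16.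
   - HMDS, then n-BuLi, then Tf2O on 10 should give 2-chloro-6-(trimethylsilyl)phenyl trifluoromethanesulfonate F4.
   - Iridium-catalysed C–H borylation ([Ir(OMe)(cod)]2, dtbpy, B2pin2, THF, 70 °C) should go to the only C–H without an ortho neighbour (para to OTf) and give the pinacol boronate F5.
   - A base-free oxidative Heck coupling with 9 (Pd(OAc)2, 2,9-dimethyl-1,10-phenanthroline, O2, DMA, 50 °C) should give the (E)-stilbene silylaryl triflate F6.
   - Diimide (2-nitrobenzenesulfonyl hydrazide, Et3N, CH2Cl2, rt) should saturate the alkene without touching C–Cl, OTf, SiMe3 or the benzyl ethers, giving 16.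

3. **Step 7.**
   - Risks: halogen selectivity may erode through oxidative addition at C–Br. Oxidative addition to the electron-rich iodophenoxide may be slow enough that the alkylborane is lost by protodeboronation or β-hydride elimination.
   - Fallback: a boron-free Heck/diimide sequence, setting out from 9 and 11 and rejoining the route at 13.
   - A ligand-free Heck reaction (Pd(OAc)2, Bu4NCl, NaHCO3, DMF, 55 °C), which engages aryl iodides only, should give the (E)-stilbene bromochlorophenol F7.
   - Diimide (TsNHNH2, NaOAc, THF/H2O, reflux) should reduce the alkene with all halogens and benzyl ethers retained, giving 13.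

**Further compounds**

F1 | step 10 | MOM-protected 3-bromophenyl seco compound | COCOc1ccc(OCc2ccccc2)cc1CCc1ccc(OCc2ccccc2)c(Oc2ccc(CCc3cccc(Br)c3)cc2)c1
F2 | step 10 | seco bromophenol | Oc1ccc(OCc2ccccc2)cc1CCc1ccc(OCc2ccccc2)c(Oc2ccc(CCc3cccc(Br)c3)cc2)c1
F3 | step 10 | di-O-benzyl dihydroptychantol A | c1ccccc1COc1ccc2c(c1)CCc1ccc(OCc3ccccc3)c(c1)Oc1ccc(cc1)CCc1cccc(c1)O2
F4 | step 8 | 2-chloro-6-(trimethylsilyl)phenyl trifluoromethanesulfonate | C[Si](C)(C)c1cccc(Cl)c1OS(=O)(=O)C(F)(F)F
F5 | step 8 | 2-chloro-4-(4,4,5,5-tetramethyl-1,3,2-dioxaborolan-2-yl)-6-(trimethylsilyl)phenyl trifluoromethanesulfonate | C[Si](C)(C)c1cc(B2OC(C)(C)C(C)(C)O2)cc(Cl)c1OS(=O)(=O)C(F)(F)F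
F6 | step 8 | (E)-stilbene silylaryl triflate | COCOc1ccc(OCc2ccccc2)cc1CCc1ccc(OCc2ccccc2)c(Oc2ccc(/C=C/c3cc(Cl)c(OS(=O)(=O)C(F)(F)F)c([Si](C)(C)C)c3)cc2)c1
F7 | step 7 | (E)-stilbene bromochlorophenol | COCOc1ccc(OCc2ccccc2)cc1CCc1ccc(OCc2ccccc2)c(Oc2ccc(/C=C/c3cc(Cl)c(O)c(Br)c3)cc2)c1
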